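Start from the leftover: in the alpha run, with X at 1.5 equiv, G stands at 86.7% of the Z charged after 2.50 d, and in the epsilon run, with X at 0.50 equiv, at 88.9%, so you have a slice of the charge that does not show as G in these readings, and the question is what that slice does as the charge rises from larch to ash by a factor of 15.0.

the same everywhere: E 4.2 mM (held)
- alpha: Z 0.020 M; X 1.5 equiv; run made earlier
- epsilon: Z 0.020 M; X 0.50 equiv; run made earlier
- larch: Z 0.020 M; X 1.00 equiv; time 5.0 d
- elm: Z 0.040 M; X 1.00 equiv; time 5.0 d
- cedar: Z 0.080 M; X 1.00 equiv; time 5.0 d
- maple: Z 0.15 M; X 1.00 equiv; time 5.0 d
- ash: Z 0.30 M; X 1.00 equiv; time 5.0 d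

| run | time / d | G / % |
|---|---|---|
| alpha | 0.500 | 86.7 |
| alpha | 1.04 | 86.3 |
| alpha | 1.67 | 86.9 |
| alpha | 2.08 | 87.1 |
| alpha | 2.50 | 86.7 |
| alpha | 3.00 | 87.0 |
| epsilon | 0.208 | 89.0 |
| epsilon | 0.625 | 89.0 |
| epsilon | 1.04 | 89.4 |
| epsilon | 1.67 | 88.8 |
| epsilon | 2.50 | 88.9 |
| epsilon | 3.00 | 88.9 |

(readings scatter by 0.3 percentage points)

- what was read earlier has a scatter of 0.3 percentage points, one standard deviation
- at the start none of E is in solution
- "hardly changes" means that all values lie within two and a half points (for a concentration: within two and a half percent of the largest)

1. amount of G at the end, in percent of the Z charged for larch, elm, cedar, maple, ash, in this order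
2. the course of these numbers from the first flask to the last (rises all the way / falls all the way / hardly changes / falls, then rises / rises, then falls)

Both levels stay flat within the scatter of 0.3 percentage points, so I read them as the end of Z. A G that decayed by itself gives a falling level, and these do not fall, so I take the loss of G to need Z, at a pace set by the product of the two. But X moves the level by 2.2 points between those two runs, so I treat X as a side matter and take the mean, 87.8%, for larch at 1.00 equiv.

Next comes E, which starts out of solution and saturates at 4.2 mM, while larch holds 4.76 times as much Z. So, on my assumption that Z takes up E to give G, E has to enter during the run, and I take its uptake as the rate-limiting step, a steady feed.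

On that picture, with the feed steady, I reckon that a small charge loses a fraction growing as the square of the charge, with zero leftover as the zero of the scale. In a large charge, I reckon, G survives mainly from the late tail, when Z has thinned, so it ends near one amount. The plainest curve with both ends puts the fraction of G at one over the square root of one plus the square of the charge in units of that amount. Larch then gives an estimated ceiling of 1.83, the G I expect a large flask to end with, counted in larch charges.

So I reckon 67.6% for elm, 41.7% for cedar, 23.8% for maple and 12.1% for ash.

The forecast, reasoning that “X rises with Z, so diversion grows”, goes from 87.9% to 69.5% and says falls all the way, the same course as mine but higher at ash.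

The flasks give 87.8%, 71.5%, 47.0%, 28.3% and 15.4%: falls all the way.

    Z + D → G (k = 12.3 L mol⁻¹ min⁻¹)
    Z + G → Q (k = 0.148 L mol⁻¹ min⁻¹)
    E ⇌ D, rate k3*(csat - [D]) (kL = 0.104 min⁻¹)
    X + D → J (k = 63.1 L mol⁻¹ min⁻¹)
    D → L (k = 9.62 × 10⁻⁴ min⁻¹)

The reaction of Z with G to Q is the main reason for the fall: with that step taken away, ash gives 100% instead of 15.4%. Counted in larch charges, the G in ash is 2.31, above my ceiling of 1.83. Maple, with half the charge of Z that ash has, holds less G by the same count, 2.12.

The earlier runs and the new flask are simulated with made-up constants; scatter was added.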